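## Retrosynthetic overview

1. The last ring formed is the pyrone ring of the coumarin, cut at C4–C4a and O1–C2 into a pentasubstituted resorcinol and a methoxymethylene ester carrying C2, C3, C4 and the dihydropyranone. The design rests on the C2'' hydroxyl of the 3-hydroxybutan-2-yl chain on C5: it is β to the arene and can hold the electrophilic C4 over C4a, the only unsubstituted benzo-ring carbon (ortho to the C8a oxygen, para to the C7 hydroxyl), through a six-membered isochroman ring that reopens as the lactone closes.
2. Resorcinol: the aryl–C1'' bond comes from copper-catalysed aryl Grignard opening of (2R,3R)-2,3-dimethyloxirane (sets C1''), followed by Mitsunobu inversion at C2'' and hydrogenolysis of benzyl ethers. The ring methyl next to the side chain is installed first by formylation and reduction.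
3. Methoxymethylene ester: the dihydropyranone ring comes from cyclodehydration of a δ-hydroxy-β,δ-diketo ester built from (R)-3-hydroxybutanoate (as Weinreb amide) and the methyl acetoacetate dianion; C4 comes from trimethyl orthoformate.
4. Ring order: benzo ring bought, dihydropyranone ring (step 14), transient isochroman ring and then the coumarin pyrone ring (step 16).

Key step: step 16

Remark 1: the commercial aryl bromide carries only the ring methyl between the two oxygens, whereas the resorcinol needs a second methyl next to the side chain; steps 1 and 2 add it.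
Remark 2: the phenols are carried as benzyl ethers (steps 3 and 4), because a final Lewis-acid demethylation could ionise the homobenzylic carbinol and acetal-type groups would release a formaldehyde equivalent onto the free arene carbon.
Remark 3: the methoxymethylene ester is used as an E/Z mixture, since the alkene geometry is erased in step 16.

## Route

Step 1
Reactants: 1 5-bromo-1,3-dimethoxy-2-methylbenzene
Product: 2 6-bromo-2,4-dimethoxy-3-methylbenzaldehyde
Conditions: Cl2CHOMe (1.3 equiv), TiCl4 (2.2 equiv), CH2Cl2, −10 to 0 °C; aq. HCl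
Reagents that add atoms: dichloromethyl methyl ether, COC(Cl)Cl; water, O
Why: Rieche formylation of an arene activated by two methoxy groups should give a single aldehyde, because the two free ring positions are equivalent by symmetry (each ortho to one methoxy group and para to the other).

Step 2
Reactants: 2 6-bromo-2,4-dimethoxy-3-methylbenzaldehyde
Product: 3 1-bromo-3,5-dimethoxy-2,4-dimethylbenzene
Conditions: Et3SiH (3 equiv), TFA, CH2Cl2, 0 °C to rt
Reagents that add atoms: none
Why: Ionic hydrogenation should reduce the protonated aldehyde and then the strongly stabilised 2,4-dimethoxybenzyl cation by hydride transfer from the silane, taking the formyl group to methyl without touching the aryl bromide.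

Step 3
Reactants: 3 1-bromo-3,5-dimethoxy-2,4-dimethylbenzene
Product: 4 5-bromo-2,4-dimethylbenzene-1,3-diol
Conditions: BBr3 (3 equiv), CH2Cl2, −78 °C to rt; H2O
Reagents that add atoms: none
Why: Lewis-acid cleavage of aryl methyl ethers (bromide attacks the methyl group of the O–B complex) is carried out here, before any side-chain alcohol exists that BBr3 could brominate.

Step 4
Reactants: 4 5-bromo-2,4-dimethylbenzene-1,3-diol
Product: 5 1,3-bis(benzyloxy)-5-bromo-2,4-dimethylbenzene
Conditions: BnBr (2.5 equiv), K2CO3 (3 equiv), DMF, 60 °C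
Reagents that add atoms: benzyl bromide, BrCc1ccccc1
Why: Williamson etherification of both phenoxides should be complete, since the benzylic halide is reactive enough even for the hydroxyl flanked by two methyl groups.

Step 5
Reactants: 6 (2R,3R)-butane-2,3-diol
Product: 7 (2R,3S)-3-bromobutan-2-yl acetate
Conditions: HBr (33% in AcOH), 0 °C to rt
Reagents that add atoms: hydrogen bromide, Br; acetic acid, CC(=O)O
Why: The monoacetate closes to a cyclic acetoxonium ion with both C–O bonds intact, and bromide opens it by SN2 with inversion at one of the two equivalent carbons, giving the erythro bromo acetate.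

Step 6
Reactants: 7 (2R,3S)-3-bromobutan-2-yl acetate
Product: 8 (2R,3R)-2,3-dimethyloxirane
Conditions: KOC5H11 (potassium pentan-1-olate), pentan-1-ol, rt to 120 °C bath, product distilled out (bp ca. 54 °C)
Reagents that add atoms: none
Why: Transesterification frees the alkoxide, which displaces the neighbouring bromide (intramolecular Williamson closure, second inversion at the same carbon), so the trans-epoxide should keep the (2R,3R) configuration of the diol.

Step 7
Reactants: 5 1,3-bis(benzyloxy)-5-bromo-2,4-dimethylbenzene; 8 (2R,3R)-2,3-dimethyloxirane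
Product: 10 (2R,3R)-3-[3,5-bis(benzyloxy)-2,4-dimethylphenyl]butan-2-ol, via aryl Grignard reagent 9 (not isolated)
Conditions: Mg, I2 (cat.), THF, 50 °C; then CuI (10 mol%), 8 (1.5 equiv), THF, −30 to 0 °C; aq. NH4Cl
Reagents that add atoms: none
Why: Copper-catalysed Grignard opening of an epoxide is an SN2 process, so the arene enters one of the two equivalent epoxide carbons with inversion while the other keeps its C–O bond, which sets the benzylic centre (C1'' of the target, R) and gives the erythro (2R,3R) alcohol.

Step 8
Reactants: 10 (2R,3R)-3-[3,5-bis(benzyloxy)-2,4-dimethylphenyl]butan-2-ol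
Product: 11 (2S,3R)-3-[3,5-bis(benzyloxy)-2,4-dimethylphenyl]butan-2-yl 4-nitrobenzoate
Conditions: 4-nitrobenzoic acid (1.5 equiv), PPh3 (1.5 equiv), DIAD (1.5 equiv), THF, 0 °C to rt
Reagents that add atoms: 4-nitrobenzoic acid, OC(=O)c1ccc(cc1)[N+](=O)[O-]
Why: In the Mitsunobu reaction the carboxylate displaces the alkoxyphosphonium group by SN2, inverting the carbinol carbon (C2'' of the target, R to S) and so turning the erythro into the required threo relationship without involving the benzylic centre.

Step 9
Reactants: 11 (2S,3R)-3-[3,5-bis(benzyloxy)-2,4-dimethylphenyl]butan-2-yl 4-nitrobenzoate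
Product: 12 (2S,3R)-3-[3,5-bis(benzyloxy)-2,4-dimethylphenyl]butan-2-ol
Conditions: K2CO3 (0.5 equiv), MeOH–THF, rt
Reagents that add atoms: none
Why: Base-catalysed methanolysis attacks the activated 4-nitrobenzoate at the acyl carbon, so the C–O bond at the stereocentre is not broken and the inverted configuration is retained.

Step 10
Reactants: 12 (2S,3R)-3-[3,5-bis(benzyloxy)-2,4-dimethylphenyl]butan-2-ol
Product: 13 5-[(2R,3S)-3-hydroxybutan-2-yl]-2,4-dimethylbenzene-1,3-diol
Conditions: H2 (1 atm), 10% Pd/C, EtOAc–MeOH, rt, product kept under Ar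
Reagents that add atoms: none
Why: Hydrogenolysis cleaves only the benzylic C–O bonds of the two aryl benzyl ethers; the side-chain hydroxyl is homobenzylic and the conditions are neutral, so both stereocentres should be untouched.

Step 11
Reactants: 14 methyl (R)-3-hydroxybutanoate
Product: 15 methyl (R)-3-[(tert-butyldimethylsilyl)oxy]butanoate
Conditions: TBSCl (1.2 equiv), imidazole (2.5 equiv), DMF, rt
Reagents that add atoms: tert-butyldimethylsilyl chloride, CC(C)(C)[Si](C)(C)Cl
Why: Imidazole-promoted silylation of the secondary alcohol protects it from the strong bases of steps 12 and 13 without touching the stereocentre.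

Step 12
Reactants: 15 methyl (R)-3-[(tert-butyldimethylsilyl)oxy]butanoate
Product: 16 (R)-3-[(tert-butyldimethylsilyl)oxy]-N-methoxy-N-methylbutanamide
Conditions: MeNH(OMe)·HCl (1.5 equiv), i-PrMgCl (3.0 equiv), THF, −20 to 0 °C
Reagents that add atoms: N,O-dimethylhydroxylamine hydrochloride, CNOC.Cl
Why: The chloromagnesium amide of N,O-dimethylhydroxylamine converts the ester directly into the Weinreb amide at low temperature, and the stereocentre is β to the carbonyl and cannot epimerise.

Step 13
Reactants: 17 methyl acetoacetate; 16 (R)-3-[(tert-butyldimethylsilyl)oxy]-N-methoxy-N-methylbutanamide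
Product: 19 methyl (7R)-7-[(tert-butyldimethylsilyl)oxy]-3,5-dioxooctanoate, via acetoacetate dianion 18 (not isolated)
Conditions: 17 (1.8 equiv), NaH (1.8 equiv), THF, 0 °C; n-BuLi (1.8 equiv), 0 °C; then 16 (1.0 equiv), −78 to 0 °C; aq. HCl (1 M)
Reagents that add atoms: none
Why: Claisen-type γ-acylation of the acetoacetate dianion at its terminal carbon by a Weinreb amide should stop at the mono-adduct, because the chelated tetrahedral intermediate survives until work-up.

Step 14
Reactants: 19 methyl (7R)-7-[(tert-butyldimethylsilyl)oxy]-3,5-dioxooctanoate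
Product: 21 methyl 2-[(2R)-2-methyl-4-oxo-3,4-dihydro-2H-pyran-6-yl]acetate, via hydroxy diketo ester 20 (not isolated)
Conditions: TFA–CH2Cl2 (1:4), H2O (2 equiv), 0 °C to rt
Reagents that add atoms: none
Why: Acid removes the silyl ether and the freed C7 hydroxyl adds to the C3 ketone, the only carbonyl it can reach through a six-membered ring (6-exo-trig hemiketal), after which dehydration gives the conjugated 2,3-dihydro-4H-pyran-4-one without ever breaking the C–O bond of the stereocentre.

Step 15
Reactants: 21 methyl 2-[(2R)-2-methyl-4-oxo-3,4-dihydro-2H-pyran-6-yl]acetate; 22 trimethyl orthoformate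
Product: 23 methyl 3-methoxy-2-[(2R)-2-methyl-4-oxo-3,4-dihydro-2H-pyran-6-yl]prop-2-enoate (E/Z mixture)
Conditions: 22 (5 equiv), Ac2O (3 equiv), ZnCl2 (5 mol%), 100 °C, MeOAc distilled off
Reagents that add atoms: none
Why: Alkoxymethylenation of an active methylene should occur here because the CH2 between the ester and the vinylogous-ester carbon enolises, attacks the dimethoxycarbenium ion from the orthoester and loses methanol, which acetic anhydride removes as methyl acetate.

Step 16
Reactants: 13 5-[(2R,3S)-3-hydroxybutan-2-yl]-2,4-dimethylbenzene-1,3-diol; 23 methyl 3-methoxy-2-[(2R)-2-methyl-4-oxo-3,4-dihydro-2H-pyran-6-yl]prop-2-enoate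
Product: 27 7-hydroxy-5-[(2R,3S)-3-hydroxybutan-2-yl]-6,8-dimethyl-3-[(2R)-2-methyl-4-oxo-3,4-dihydro-2H-pyran-6-yl]-2H-chromen-2-one, via mixed enol ether 24 (not isolated), via isochroman adduct 25 (not isolated), via arylidene ester 26 (not isolated)
Conditions: 13 (1.0 equiv), 23 (1.2 equiv), CSA (0.2 equiv), 1,2-dichloroethane, 5 Å MS, Ar, 40 °C then 80 °C
Reagents that add atoms: none
Why: Proposed new method: acid should exchange the enol-ether methoxy group of 23 for the C2'' hydroxyl of 13 by addition–elimination (24), after which the protonated β-alkoxyacrylate, an oxocarbenium ion held beside C4a, is captured by the arene to give isochroman 25; 25 has an acidic hydrogen on the future C3 (between the ester and the vinylogous ester) and a benzylic C4–O bond activated by the ortho and para hydroxyls, so it should reopen by retro-oxa-Michael elimination to arylidene ester 26, whose C8a hydroxyl then closes the lactone with loss of methanol and pulls the reversible steps forward. The closest known chemistry is the Pechmann-type condensation of resorcinols with alkoxymethylene esters to 3-substituted coumarins and the oxa-Pictet–Spengler cyclisation of 2-arylethanols with enol ethers, but running the two through a side-chain hydroxyl tether has no direct precedent. The transient isochroman ring closes 6-exo-trig on the acrylate C=C (equivalently 6-endo-trig on the oxocarbenium C=O), and the lactone ring, the only ring kept, closes 6-exo-trig on the ester carbonyl. No stereocentre is created in the product, because the two formed in 25 (C4 and C3) are erased by the elimination, and the three existing ones lie outside the reacting bonds and should survive a mild sulfonic acid. The step needs a single site of C–C bond formation and a single lactonising phenol, and the substrate offers nothing else: C4a is the one unsubstituted arene carbon, the tether reaches it only through a six-membered ring, the C8a hydroxyl alone is within reach of the ester, and enol ethers formed at the phenols cannot cyclise and should simply revert.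

## Compound list

1 | 5-bromo-1,3-dimethoxy-2-methylbenzene | COc1cc(Br)cc(OC)c1C | starting material
2 | 6-bromo-2,4-dimethoxy-3-methylbenzaldehyde | COc1cc(Br)c(C=O)c(OC)c1C | intermediate
3 | 1-bromo-3,5-dimethoxy-2,4-dimethylbenzene | COc1cc(Br)c(C)c(OC)c1C | intermediate
4 | 5-bromo-2,4-dimethylbenzene-1,3-diol | Cc1c(O)cc(Br)c(C)c1O | intermediate
5 | 1,3-bis(benzyloxy)-5-bromo-2,4-dimethylbenzene | Cc1c(OCc2ccccc2)cc(Br)c(C)c1OCc1ccccc1 | intermediate
6 | (2R,3R)-butane-2,3-diol | C[C@@H](O)[C@@H](C)O | starting material
7 | (2R,3S)-3-bromobutan-2-yl acetate | C[C@@H](OC(C)=O)[C@H](C)Br | intermediate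
8 | (2R,3R)-2,3-dimethyloxirane | C[C@H]1O[C@@H]1C | intermediate
9 | [3,5-bis(benzyloxy)-2,4-dimethylphenyl]magnesium bromide | Cc1c(OCc2ccccc2)cc([Mg]Br)c(C)c1OCc1ccccc1 | intermediate
10 | (2R,3R)-3-[3,5-bis(benzyloxy)-2,4-dimethylphenyl]butan-2-ol | Cc1c(OCc2ccccc2)cc([C@@H](C)[C@@H](C)O)c(C)c1OCc1ccccc1 | intermediate
11 | (2S,3R)-3-[3,5-bis(benzyloxy)-2,4-dimethylphenyl]butan-2-yl 4-nitrobenzoate | Cc1c(OCc2ccccc2)cc([C@@H](C)[C@H](C)OC(=O)c2ccc(cc2)[N+](=O)[O-])c(C)c1OCc1ccccc1 | intermediate
12 | (2S,3R)-3-[3,5-bis(benzyloxy)-2,4-dimethylphenyl]butan-2-ol | Cc1c(OCc2ccccc2)cc([C@@H](C)[C@H](C)O)c(C)c1OCc1ccccc1 | intermediate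
13 | 5-[(2R,3S)-3-hydroxybutan-2-yl]-2,4-dimethylbenzene-1,3-diol | Cc1c(O)c(C)c(O)cc1[C@@H](C)[C@H](C)O | intermediate
14 | methyl (R)-3-hydroxybutanoate | C[C@@H](O)CC(=O)OC | starting material
15 | methyl (R)-3-[(tert-butyldimethylsilyl)oxy]butanoate | C[C@@H](O[Si](C)(C)C(C)(C)C)CC(=O)OC | intermediate
16 | (R)-3-[(tert-butyldimethylsilyl)oxy]-N-methoxy-N-methylbutanamide | C[C@@H](O[Si](C)(C)C(C)(C)C)CC(=O)N(C)OC | intermediate
17 | methyl acetoacetate | CC(=O)CC(=O)OC | starting material
18 | lithium sodium dienolate of methyl acetoacetate (dianion) | [Li+].[Na+].C=C([O-])C=C([O-])OC | intermediate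
19 | methyl (7R)-7-[(tert-butyldimethylsilyl)oxy]-3,5-dioxooctanoate | C[C@@H](O[Si](C)(C)C(C)(C)C)CC(=O)CC(=O)CC(=O)OC | intermediate
20 | methyl (7R)-7-hydroxy-3,5-dioxooctanoate | C[C@@H](O)CC(=O)CC(=O)CC(=O)OC | intermediate
21 | methyl 2-[(2R)-2-methyl-4-oxo-3,4-dihydro-2H-pyran-6-yl]acetate | COC(=O)CC1=CC(=O)C[C@@H](C)O1 | intermediate
22 | trimethyl orthoformate | COC(OC)OC | starting material
23 | methyl 3-methoxy-2-[(2R)-2-methyl-4-oxo-3,4-dihydro-2H-pyran-6-yl]prop-2-enoate (E/Z mixture) | COC=C(C(=O)OC)C1=CC(=O)C[C@@H](C)O1 | intermediate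
24 | methyl 3-{[(2S,3R)-3-(3,5-dihydroxy-2,4-dimethylphenyl)butan-2-yl]oxy}-2-[(2R)-2-methyl-4-oxo-3,4-dihydro-2H-pyran-6-yl]prop-2-enoate | Cc1c(O)c(C)c(O)cc1[C@@H](C)[C@H](C)OC=C(C(=O)OC)C2=CC(=O)C[C@@H](C)O2 | intermediate
25 | methyl 2-[(3S,4R)-6,8-dihydroxy-3,4,5,7-tetramethyl-3,4-dihydro-1H-isochromen-1-yl]-2-[(2R)-2-methyl-4-oxo-3,4-dihydro-2H-pyran-6-yl]acetate (epimers at C1 and the ester α-carbon) | Cc1c(O)c(C)c(O)c2c1[C@@H](C)[C@H](C)OC2C(C(=O)OC)C3=CC(=O)C[C@@H](C)O3 | intermediate
26 | methyl 3-{2,4-dihydroxy-6-[(2R,3S)-3-hydroxybutan-2-yl]-3,5-dimethylphenyl}-2-[(2R)-2-methyl-4-oxo-3,4-dihydro-2H-pyran-6-yl]prop-2-enoate | Cc1c(O)c(C)c(O)c(C=C(C(=O)OC)C2=CC(=O)C[C@@H](C)O2)c1[C@@H](C)[C@H](C)O | intermediate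
27 | 7-hydroxy-5-[(2R,3S)-3-hydroxybutan-2-yl]-6,8-dimethyl-3-[(2R)-2-methyl-4-oxo-3,4-dihydro-2H-pyran-6-yl]-2H-chromen-2-one | Cc1c(O)c(C)c2oc(=O)c(C3=CC(=O)C[C@@H](C)O3)cc2c1[C@@H](C)[C@H](C)O | target

## Step count and risks

Total step count: 16.
Longest linear sequence: 9 steps (1, 2, 3, 4, 7, 8, 9, 10, 16).

Steps most likely to fail:

1. Step 16. Exchange of the enol-ether methoxy group for the hindered secondary hydroxyl may be slower than reversible O-vinylation of the phenols. The isochroman adduct may also stall without eliminating, or prolonged acid may reversibly open the dihydropyranone at its ring C–O bond and erode that stereocentre.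
   Fallback (known chemistry, polarity of the coupling reversed): it sets out from 13 and 21. Resorcinol 13 is formylated at its only free ring carbon with triethyl orthoformate and TFA; the side-chain hydroxyl closes onto the new carbon and the cyclised quinone methide (3S,4R)-8-hydroxy-3,4,5,7-tetramethyl-4,6-dihydro-3H-isochromen-6-one F1 should result. F1 then takes up the active methylene of 21 at C1 under catalytic Et3N in MeCN, a Knoevenagel-type coumarin synthesis on a masked salicylaldehyde, which rearomatises the arene and gives 25. Warming with CSA completes elimination and lactonisation through 26. The fallback comes back to the route at 25 and ends at 27.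

2. Step 15. The methylene is only vinylogously activated, so condensation may be sluggish. The orthoester-derived cation may instead attack the ring carbon α to the ketone, and at the temperature needed the dihydropyranone may racemise by reversible ring opening.
   Fallback: it sets out from 21. Condensation with N,N-dimethylformamide dimethyl acetal in toluene at 50 °C should give methyl 3-(dimethylamino)-2-[(2R)-2-methyl-4-oxo-3,4-dihydro-2H-pyran-6-yl]prop-2-enoate F2. Hydrolysis with dilute aqueous HCl in THF gives methyl 3-hydroxy-2-[(2R)-2-methyl-4-oxo-3,4-dihydro-2H-pyran-6-yl]prop-2-enoate F3. O-Methylation of this enol with trimethylsilyldiazomethane in MeOH–toluene comes back to the route at 23.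

3. Step 7. The 2,3-disubstituted epoxide opens slowly, so magnesium halide may isomerise it to butanone or open it to the bromohydrin first, and the volatile epoxide may be lost before it reacts.
   Fallback: it sets out from 6 and uses Grignard reagent 9 made from 5. Diol 6 with SOCl2 gives (4R,5R)-4,5-dimethyl-1,3,2-dioxathiolane 2-oxide F4, which RuCl3 (cat.) and NaIO4 oxidise to the non-volatile (4R,5R)-4,5-dimethyl-1,3,2-dioxathiolane 2,2-dioxide F5. Reagent 9 with CuI (cat.) in THF opens F5 by SN2 with inversion to (2R,3R)-3-[3,5-bis(benzyloxy)-2,4-dimethylphenyl]butan-2-yl hydrogen sulfate F6. Hydrolysis with catalytic H2SO4 and water in THF comes back to the route at 10.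

## Further compounds

F1 | step 16 | (3S,4R)-8-hydroxy-3,4,5,7-tetramethyl-4,6-dihydro-3H-isochromen-6-one | O=C1C(C)=C(O)C2=CO[C@@H](C)[C@H](C)C2=C1C
F2 | step 15 | methyl 3-(dimethylamino)-2-[(2R)-2-methyl-4-oxo-3,4-dihydro-2H-pyran-6-yl]prop-2-enoate | CN(C)C=C(C(=O)OC)C1=CC(=O)C[C@@H](C)O1
F3 | step 15 | methyl 3-hydroxy-2-[(2R)-2-methyl-4-oxo-3,4-dihydro-2H-pyran-6-yl]prop-2-enoate | OC=C(C(=O)OC)C1=CC(=O)C[C@@H](C)O1
F4 | step 7 | (4R,5R)-4,5-dimethyl-1,3,2-dioxathiolane 2-oxide | C[C@H]1OS(=O)O[C@@H]1C
F5 | step 7 | (4R,5R)-4,5-dimethyl-1,3,2-dioxathiolane 2,2-dioxide | C[C@H]1OS(=O)(=O)O[C@@H]1C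
F6 | step 7 | (2R,3R)-3-[3,5-bis(benzyloxy)-2,4-dimethylphenyl]butan-2-yl hydrogen sulfate | Cc1c(OCc2ccccc2)cc([C@@H](C)[C@@H](C)OS(=O)(=O)O)c(C)c1OCc1ccccc1
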